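## Structural features

1. Prostanoid numbering is used: C1 is the carboxyl carbon, the ring is C8–C12, and C20 is the end of the lower chain.
2. The core is one cyclopentanone (C11=O). It carries a free secondary alcohol at C9, the C1–C7 acid chain with a Z-C5=C6 alkene on C8, and the saturated C13–C20 chain with a second ketone at C15 on C12.
3. The stereocentres C9, C8 and C12 are contiguous: the C9 hydroxyl and the C8 chain are cis, and the C8 and C12 chains are trans (8R,9S,12R).
4. C12 is alpha to C11=O and can epimerise toward the favoured 8,12-trans isomer, whereas C8 and C9 cannot be corrected once set.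
5. The array is fragile. C9–OH is beta to C11=O and is lost by E1cB dehydration, the two ketones are 1,5-related so base also starts an intramolecular aldol, and the Z-alkene must not isomerise.
6. The real difficulty is to build the 8,9-cis/8,12-trans ring and to reveal two ketones beside one free alcohol without late oxidations, C9/C11 oxygen differentiation or basic deprotections.
7. The feature exploited is the 1,5-diketone C11(=O)–C12–C13–C14–C15(=O), half in the ring and half in the lower chain. It is the retron of a de Mayo reaction, so C11–C12 (ring closure) and C13–C14 (chain junction) can be made together from a 1,3-diketone in which C11 and C14 are still bonded.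
8. In one sentence: the ring and the lower-chain junction arise by intramolecular enol–alkene [2+2] photocycloaddition and retro-aldol cleavage of an acyclic 8-vinyl-9-hydroxy-11,13-diketone.

## Logic of the disconnections

**18 ⇒ 17.** No skeletal bond is cut; the Z-C5=C6 alkene is taken back to a C5≡C6 alkyne. A Z-alkene could lose its geometry or compete under irradiation, whereas an alkyne has no geometry to lose. After the key step it is the only C–C multiple bond left. The gain is that the whole upper chain can be carried from the first step. The forward step must stop at the alkene and stay neutral.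

**17 ⇒ 15 (through 16).** The bonds cut are C11–C12 (ring) and C13–C14 (chain junction); in the backward sense C11–C14 is re-made. The 1,5-diketone becomes a 1,3-diketone tethered by C10–C9–C8 to a vinyl group (C12=C13). The ring, one stereocentre and the ketone placement all disappear, leaving an open chain with two adjacent stereocentres and no protecting group. The forward step must react through the C11 enol, in the straight sense, at the vinyl group only, and from the face that sets 12R.

**15 ⇒ 14 ⇒ 12.** No skeletal bond is cut. C11=O is masked as a dithioketal and the acid as its methyl ester. With C11 masked, C9–OH is not yet beta to a carbonyl, so the one basic step of the route (ester cleavage) can be done safely. The forward unmasking must not touch the alkene, the alkyne or the liberated diketone.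

**12 ⇒ 4 + 10.** The bond cut is C8–C9. It joins the two halves at the only pair of fixed stereocentres. A homoallylic alcohol with a vinyl branch is the retron of an allylboration. The 8,9-cis ring relationship corresponds to the open-chain anti isomer, which an E-allylboronate delivers. The gain is two achiral fragments of similar size. The forward step needs an E-configured reagent, catalyst control of the aldehyde face, and chemoselection of aldehyde over ketone.

**10 ⇒ 9 ⇒ 8 ⇒ 5 + 6.** The bonds cut are the two C11–S bonds and C14–C15. An ynone places the electrophilic carbon exactly at C11, so the mask is installed regiospecifically. The unmasked 3,5-dioxo aldehyde would not be a usable compound. The forward steps are acetylide acylation that stops at the ketone, double thiol addition, and an oxidation that spares sulfur.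

**4 ⇒ 3 ⇒ 1 + 2.** The bonds cut are C13–B and C6–C7. A symmetrical E-C4 dielectrophile serves first as the acceptor for the terminal alkyne and then as the source of the allylboron unit. The forward steps need monosubstitution without allylic transposition, and a borylation that keeps the linear E geometry.

## Other disconnections considered

**Alternative 1:** This is the first plan that comes to mind.
- **Cut:** C5=C6 and C13–C14 on a preformed bicyclic lactone.
- **Forward key step:** A Horner–Wadsworth–Emmons olefination of the lactone aldehyde A1 builds the lower chain. Lactone reduction and a Wittig reaction then build the upper chain.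
- **Ground for preferring the chosen plan:** A1 brings the ring and its stereocentres, but its oxidation pattern is the opposite of what is needed. C9 and C11 both arrive as alcohols and must be told apart. The C13=C14 enone must be saturated before C5=C6 exists. The basic ylide step must precede both ketones, so C11 and C15 must be oxidised at the very end with C9 protected, and the last step is a deprotection on the beta-hydroxy ketone. This costs several protecting-group and redox operations that the chosen plan avoids altogether.

**Alternative 2:**
- **Cut:** C7–C8 and C12–C13, using the same 1,5-diketone in its polar (Michael) sense.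
- **Forward key step:** A C1–C7 allylic copper reagent adds to the enone A2, and the enolate is trapped with the vinyl ketone A3.
- **Ground for preferring the chosen plan:** The nucleophile must add anti to the C9 silyloxy group, so the adduct A4 is 8,9-trans while the target is 8,9-cis. Inversion at C9 of a beta-oxy ketone invites elimination. Allylic copper reagents raise an alpha/gamma regiochemistry problem. The enolate can equilibrate toward C10 and expel the silyloxy group before it meets A3. The plan is short, but it sets the hardest relationship the wrong way.

**Alternative 3:**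
- **Cut:** C11–C12, C13–C14 and C14–C15, with a temporary C11=C15 double bond.
- **Forward key step:** A Pauson–Khand reaction of a 1,6-enyne with the same C10–C9–C8 tether gives the bicyclic enone A5. C14=O is then deoxygenated and C11=C15 is cleaved oxidatively.
- **Ground for preferring the chosen plan:** It closes the same ring bond, but C14 arrives as a carbonyl that must be removed. The oxidative cleavage must distinguish C11=C15 from the unsaturation of the upper chain. The cobalt reagent would bind any alkyne in that chain, so the chain must be completed late. Three or four operations replace what the photochemical step does in one.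

Key step: step 9

Assumption: on its accepted transition-state model, the (R)-enantiomer of the phosphoric acid in step 6 directs the allyl group to the Re face of an aliphatic aldehyde; the (S)-acid is equally available should the sense be opposite.

Assumption: 1, 2, 5 and 6 are taken as commercially available.

## Steps

Step 1
Reactants: 1 methyl hex-5-ynoate; 2 (E)-1,4-dibromobut-2-ene (4 equiv)
Product: 3 methyl (E)-10-bromodec-8-en-5-ynoate
Conditions: CuI (10 mol %), K2CO3, n-Bu4NBr, DMF, rt
Reagents that add atoms: none
Why: Copper-catalysed SN2 coupling of a terminal alkyne with an allylic bromide, a standard entry to skipped enynes; the excess of symmetrical 2 suppresses double substitution, and the E geometry is carried over unchanged.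

Step 2
Reactants: 3 methyl (E)-10-bromodec-8-en-5-ynoate
Product: 4 methyl (E)-10-(4,4,5,5-tetramethyl-1,3,2-dioxaborolan-2-yl)dec-8-en-5-ynoate
Conditions: Pd2(dba)3 (1 mol %), B2pin2 (1.1 equiv), THF, 60 °C
Reagents that add atoms: bis(pinacolato)diboron, CC1(C)OB(OC1(C)C)B1OC(C)(C)C(C)(C)O1
Why: Known palladium-catalysed borylation of allylic halides (oxidative addition to zerovalent palladium, transmetalation with the diboron reagent, reductive elimination at the less hindered terminus), which gives the linear E-allylboronate; copper catalysis is avoided because it would transpose the allyl unit.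

Step 3
Reactants: 5 but-3-yn-1-ol; 6 N-methoxy-N-methylhexanamide
Product: 8 1-hydroxydec-3-yn-5-one, via dilithiated but-3-yn-1-ol 7 (not isolated)
Conditions: n-BuLi (2.1 equiv), THF, −78 °C; then 6, −78 → 0 °C; inverse quench into cold 1 M HCl
Reagents that add atoms: none
Why: Acylation of a lithium acetylide by an N-methoxy-N-methylamide, which stops at the ketone stage because the adduct collapses only on quench; the acidic inverse quench keeps the released amine from adding to the ynone.

Step 4
Reactants: 8 1-hydroxydec-3-yn-5-one
Product: 9 1-[2-(2-hydroxyethyl)-1,3-dithian-2-yl]heptan-2-one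
Conditions: HS(CH2)3SH (1.1 equiv), NaOMe (0.3 equiv), MeOH/CH2Cl2 4:1, −10 °C → rt
Reagents that add atoms: propane-1,3-dithiol, SCCCS
Why: Double thia-Michael addition of a 1,3-dithiol to an ynone, a known route to beta-keto-1,3-dithianes; both C–S bonds form at the beta carbon (C11), the second one intramolecularly, so the mask sits on C11 and C15 stays a ketone.

Step 5
Reactants: 9 1-[2-(2-hydroxyethyl)-1,3-dithian-2-yl]heptan-2-one
Product: 10 2-[2-(2-oxoheptyl)-1,3-dithian-2-yl]acetaldehyde
Conditions: (COCl)2, DMSO, CH2Cl2, −78 °C; Et3N, −78 → −20 °C
Reagents that add atoms: none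
Why: Swern oxidation, which tolerates thioacetals; the low temperature and short contact with Et3N keep the aldehyde from losing thiolate and the 1,5-keto aldehyde from aldolising, and 10 is used promptly.

Step 6
Reactants: 4 methyl (E)-10-(4,4,5,5-tetramethyl-1,3,2-dioxaborolan-2-yl)dec-8-en-5-ynoate; 10 2-[2-(2-oxoheptyl)-1,3-dithian-2-yl]acetaldehyde
Product: 12 methyl (8R,9S)-8-ethenyl-9-hydroxy-10-[2-(2-oxoheptyl)-1,3-dithian-2-yl]dec-5-ynoate, via pinacol borate ester 11 (not isolated)
Conditions: (R)-3,3'-bis(2,4,6-triisopropylphenyl)-1,1'-binaphthyl-2,2'-diyl hydrogen phosphate (5 mol %), 4 Å MS, toluene, −30 °C; then H2O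
Reagents that add atoms: none
Why: Chiral Brønsted acid-catalysed allylboration through a closed chair (Zimmerman–Traxler) transition state; the E-boronate places C7 equatorial and gives the 8,9-anti alcohol (8,9-cis once the ring is closed), while the phosphate, bound to a boronate oxygen and the formyl hydrogen, selects the Re face and sets 9S and with it 8R. The C15 ketone is inert toward a pinacol allylboronate under these conditions.

Step 7
Reactants: 12 methyl (8R,9S)-8-ethenyl-9-hydroxy-10-[2-(2-oxoheptyl)-1,3-dithian-2-yl]dec-5-ynoate
Product: 14 (8R,9S)-8-ethenyl-9-hydroxy-10-[2-(2-oxoheptyl)-1,3-dithian-2-yl]dec-5-ynoic acid, via lithium carboxylate 13 (not isolated)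
Conditions: LiOH (3 equiv), THF/H2O 3:1, 0 °C → rt; then 1 M HCl to pH 4, 0 °C
Reagents that add atoms: lithium hydroxide, [Li+].[OH-]
Why: Ester saponification, placed here on purpose: with C11 masked there is no beta-hydroxy ketone and no 1,3- or 1,5-diketone, so neither retro-aldol, dehydration nor aldolisation can occur, and beta-keto dithianes are formed under alkoxide and tolerate it.

Step 8
Reactants: 14 (8R,9S)-8-ethenyl-9-hydroxy-10-[2-(2-oxoheptyl)-1,3-dithian-2-yl]dec-5-ynoic acid
Product: 15 (8R,9S)-8-ethenyl-9-hydroxy-11,13-dioxooctadec-5-ynoic acid
Conditions: PhI(OCOCF3)2 (1.2 equiv), MeCN/H2O 9:1, 0 °C, 15 min; pH 7 buffer work-up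
Reagents that add atoms: water, O
Why: Oxidative hydrolysis of a dithiane with a trivalent iodine reagent, a known method that spares alkenes, alkynes, alcohols and acids because sulfur is by far the best nucleophile present; near-stoichiometric oxidant, water and a short cold contact protect the liberated diketone, and 15 is irradiated without storage.

Step 9
Reactants: 15 (8R,9S)-8-ethenyl-9-hydroxy-11,13-dioxooctadec-5-ynoic acid
Product: 17 7-[(1R,2R,5S)-5-hydroxy-3-oxo-2-(3-oxooctyl)cyclopentyl]hept-5-ynoic acid, via bicyclo[3.2.0]heptanol photoadduct 16 (not isolated)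
Conditions: hν (medium-pressure Hg lamp, Pyrex filter, λ > 290 nm), degassed CH2Cl2 (5 mM), 0 °C; then rt in the dark until 16 is consumed
Reagents that add atoms: none
Why: Intramolecular de Mayo reaction, a known [2+2] photocycloaddition–retro-aldol sequence of alkenyl-tethered 1,3-diketones. Light is absorbed by the hydrogen-bonded enol C11(OH)=C14–C15=O, whose excited state attacks the vinyl group at C12 through C11, a 5-exo-trig closure of the cyclopentane that follows the rule of five for the three-atom tether C10–C9–C8 and leaves a 1,4-biradical (C14 acyl-stabilised, C13 primary). Radical recombination C13–C14 closes the four-membered ring, necessarily cis-fused, and gives 16. In 16 the C11 hydroxyl is beta to C15=O across a strained bond, so retro-aldol cleavage of C11–C14 follows in the flask and turns the 1,3-diketone of 15 into the 1,5-diketone of 17, with C11=O in the ring and C15=O in the chain. C12 is the only new stereocentre that survives (C11 and C14 of 16 are erased): since the C8 chain and the C9 hydroxyl are cis to each other, both can sit on the convex face of the bicyclo[3.2.0]heptane only if the cyclobutane is built on the opposite face, which puts C13 trans to the C8 chain (12R). The same isomer is the thermodynamic one, because C12 ends alpha to C11=O and the 8,12-trans cyclopentanone is favoured. Three selectivities are needed: the C11 enol must react and not the C15 enol (the tautomers interconvert faster than either cyclises, and only the former has a five-membered closure open to it), addition must be straight and not crossed (again the rule of five), and the vinyl group must react and not the C5≡C6 alkyne (internal and reachable only by a six-membered closure). The intense enol band screens the weak n–π* bands of the ketones in 17 until conversion is high, at which point irradiation is stopped.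

Step 10
Reactants: 17 7-[(1R,2R,5S)-5-hydroxy-3-oxo-2-(3-oxooctyl)cyclopentyl]hept-5-ynoic acid
Product: 18 (Z)-7-[(1R,2R,5S)-5-hydroxy-3-oxo-2-(3-oxooctyl)cyclopentyl]hept-5-enoic acid (13,14-dihydro-15-keto-PGD2)
Conditions: H2 (1 atm), Pd/CaCO3 poisoned with Pb(OAc)2, quinoline, EtOAc, 0 °C → rt, stopped after 1 equiv H2
Reagents that add atoms: none
Why: Lindlar-type semihydrogenation; syn delivery of H2 on the poisoned palladium surface gives the Z-alkene, the alkyne is the only C–C multiple bond left, and the neutral medium leaves C12, the beta-hydroxy ketone and the 1,5-diketone untouched.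

## Compound list

1 | methyl hex-5-ynoate | C#CCCCC(=O)OC | starting material
2 | (E)-1,4-dibromobut-2-ene | BrC/C=C/CBr | starting material
3 | methyl (E)-10-bromodec-8-en-5-ynoate | COC(=O)CCCC#CC/C=C/CBr | intermediate
4 | methyl (E)-10-(4,4,5,5-tetramethyl-1,3,2-dioxaborolan-2-yl)dec-8-en-5-ynoate | COC(=O)CCCC#CC/C=C/CB1OC(C)(C)C(C)(C)O1 | intermediate
5 | but-3-yn-1-ol | C#CCCO | starting material
6 | N-methoxy-N-methylhexanamide | CCCCCC(=O)N(C)OC | starting material
7 | dilithiated but-3-yn-1-ol (not isolated) | [Li]C#CCCO[Li] | intermediate
8 | 1-hydroxydec-3-yn-5-one | CCCCCC(=O)C#CCCO | intermediate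
9 | 1-[2-(2-hydroxyethyl)-1,3-dithian-2-yl]heptan-2-one | CCCCCC(=O)CC1(CCO)SCCCS1 | intermediate
10 | 2-[2-(2-oxoheptyl)-1,3-dithian-2-yl]acetaldehyde | CCCCCC(=O)CC1(CC=O)SCCCS1 | intermediate
11 | methyl (8R,9S)-8-ethenyl-10-[2-(2-oxoheptyl)-1,3-dithian-2-yl]-9-[(4,4,5,5-tetramethyl-1,3,2-dioxaborolan-2-yl)oxy]dec-5-ynoate (not isolated) | CCCCCC(=O)CC1(C[C@H](OB2OC(C)(C)C(C)(C)O2)[C@@H](C=C)CC#CCCCC(=O)OC)SCCCS1 | intermediate
12 | methyl (8R,9S)-8-ethenyl-9-hydroxy-10-[2-(2-oxoheptyl)-1,3-dithian-2-yl]dec-5-ynoate | CCCCCC(=O)CC1(C[C@H](O)[C@@H](C=C)CC#CCCCC(=O)OC)SCCCS1 | intermediate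
13 | lithium (8R,9S)-8-ethenyl-9-hydroxy-10-[2-(2-oxoheptyl)-1,3-dithian-2-yl]dec-5-ynoate (not isolated) | CCCCCC(=O)CC1(C[C@H](O)[C@@H](C=C)CC#CCCCC(=O)[O-])SCCCS1.[Li+] | intermediate
14 | (8R,9S)-8-ethenyl-9-hydroxy-10-[2-(2-oxoheptyl)-1,3-dithian-2-yl]dec-5-ynoic acid | CCCCCC(=O)CC1(C[C@H](O)[C@@H](C=C)CC#CCCCC(=O)O)SCCCS1 | intermediate
15 | (8R,9S)-8-ethenyl-9-hydroxy-11,13-dioxooctadec-5-ynoic acid | CCCCCC(=O)CC(=O)C[C@H](O)[C@@H](C=C)CC#CCCCC(=O)O | intermediate
16 | 7-[(1R,3S,4R,5R)-7-hexanoyl-1,3-dihydroxybicyclo[3.2.0]heptan-4-yl]hept-5-ynoic acid, epimers at the acyl-bearing carbon (not isolated) | CCCCCC(=O)C1C[C@@H]2[C@@H](CC#CCCCC(=O)O)[C@@H](O)C[C@]12O | intermediate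
17 | 7-[(1R,2R,5S)-5-hydroxy-3-oxo-2-(3-oxooctyl)cyclopentyl]hept-5-ynoic acid | CCCCCC(=O)CC[C@H]1C(=O)C[C@H](O)[C@@H]1CC#CCCCC(=O)O | intermediate
18 | (Z)-7-[(1R,2R,5S)-5-hydroxy-3-oxo-2-(3-oxooctyl)cyclopentyl]hept-5-enoic acid | CCCCCC(=O)CC[C@H]1C(=O)C[C@H](O)[C@@H]1C/C=C\CCCC(=O)O | target

## Step count and least certain steps

Total step count: 10. Longest linear sequence: 8 (steps 3–10). All twenty carbons come from 1 (C1–C6), 2 (C7, C8, C12, C13), 5 (C9, C10, C11, C14) and 6 (C15–C20).

**Step 9 (key step).** Several things may go wrong.
- The open-chain enol may lose its excitation by twisting about C11=C14 faster than the vinyl group traps it.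
- Part of the material may react through the C15 enol or at the alkyne by six-membered closures.
- Prolonged irradiation may start alpha-cleavage and gamma-hydrogen abstraction at the saturated ketones of the product.
- Facial selection at C12 may be incomplete. It can be corrected by equilibration only with caution, because base also dehydrates across C9–C10.

The fallback fixes the enol in a temporary ring and separates cycloaddition from cleavage. It sets out from 12. Unmasking as in step 8 gives the hydroxy diketone methyl ester F1. 1,1'-Carbonyldiimidazole with a trace of DBU ties O9 to the enol oxygen on C11, the only enol oxygen within reach of a six-membered ring, and gives the cyclic enol carbonate F2. Irradiation of such a regiodefined enol ester is the established two-stage variant of the de Mayo reaction and gives the cyclobutane carbonate F3. In F3 the O9–C(=O)–O11 bridge forces the four-membered ring onto the face opposite to O9 and so fixes C12. Brief hydrolysis (K2CO3, aqueous MeOH, 0 °C) frees the C11 alkoxide, which fragments to the diketo ester F4. Porcine liver esterase at pH 7 then comes back to the route at 17.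

**Step 8.** The liberated, nucleophilic diketone may be oxidised further by the trivalent iodine reagent. The acid released may also promote ring closure of the C9 hydroxyl onto C15 with loss of water. The fallback blocks the hydroxyl before the diketone exists and carries the block through the photoreaction. It sets out from 12. Silylation (TBSOTf, 2,6-lutidine) gives the silyl ether ester F5, and LiOH gives the silyl ether acid F6. Unmasking then gives the silyl-protected diketone acid F7, which can no longer cyclise and dissolves in hydrocarbon solvents that favour the chelated enol. Irradiation as in step 9 gives the silylated cyclopentanone F8. HF·pyridine in MeCN at 0 °C comes back to the route at 17.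

**Step 6.** The hindered aldehyde, quaternary at its beta carbon, may react slowly and with insufficient facial control, and the acid catalyst may start self-aldolisation of the 1,5-keto aldehyde. The fallback replaces the boron chemistry by a catalytic asymmetric Nozaki–Hiyama–Kishi allylation. It sets out from 3 and 10, so step 2 is skipped. CrCl2 (10 mol %), Mn, Me3SiCl and a chiral bis(oxazoline)-type ligand in THF generate an allylchromium species. This equilibrates to the E form and adds through its gamma carbon in a chair to give the anti adduct as the trimethylsilyl ether F9. Dilute citric acid in MeOH comes back to the route at 12. Divalent chromium chemistry selects aldehydes over ketones and esters.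

**Step 2.** The allylpalladium stage may undergo beta-hydride loss at the doubly activated C7 methylene, or the E geometry and the linear regiochemistry may erode. The fallback builds the allylboronate by one-carbon homologation instead of substitution. It sets out from 1. Copper-mediated coupling with propargyl bromide (CuI, K2CO3, NaI, DMF) gives the skipped diyne F10. Hydroboration of its terminal alkyne (pinacolborane, Cp2ZrHCl 10 mol %) gives the E-alkenylboronate F11. Matteson homologation (BrCH2Cl, n-BuLi, THF, −78 °C → rt) inserts C13 with retention of geometry and comes back to the route at 4.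

## Further compounds

F1 | step 9 | methyl (8R,9S)-8-ethenyl-9-hydroxy-11,13-dioxooctadec-5-ynoate | CCCCCC(=O)CC(=O)C[C@H](O)[C@@H](C=C)CC#CCCCC(=O)OC
F2 | step 9 | methyl (8R)-8-[(4S,6Z)-2-oxo-6-(2-oxoheptylidene)-1,3-dioxan-4-yl]dec-9-en-5-ynoate | O=C1O[C@H]([C@@H](C=C)CC#CCCCC(=O)OC)C/C(O1)=C/C(=O)CCCCC
F3 | step 9 | cyclobutane carbonate, the 9,11-O-carbonyl derivative of the methyl ester of 16 | CCCCCC(=O)C1C[C@@H]2[C@@H](CC#CCCCC(=O)OC)[C@@H]3C[C@]12OC(=O)O3
F4 | step 9 | methyl 7-[(1R,2R,5S)-5-hydroxy-3-oxo-2-(3-oxooctyl)cyclopentyl]hept-5-ynoate | CCCCCC(=O)CC[C@H]1C(=O)C[C@H](O)[C@@H]1CC#CCCCC(=O)OC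
F5 | step 8 | methyl (8R,9S)-9-[tert-butyl(dimethyl)silyl]oxy-8-ethenyl-10-[2-(2-oxoheptyl)-1,3-dithian-2-yl]dec-5-ynoate | CCCCCC(=O)CC1(C[C@H](O[Si](C)(C)C(C)(C)C)[C@@H](C=C)CC#CCCCC(=O)OC)SCCCS1
F6 | step 8 | (8R,9S)-9-[tert-butyl(dimethyl)silyl]oxy-8-ethenyl-10-[2-(2-oxoheptyl)-1,3-dithian-2-yl]dec-5-ynoic acid | CCCCCC(=O)CC1(C[C@H](O[Si](C)(C)C(C)(C)C)[C@@H](C=C)CC#CCCCC(=O)O)SCCCS1
F7 | step 8 | (8R,9S)-9-[tert-butyl(dimethyl)silyl]oxy-8-ethenyl-11,13-dioxooctadec-5-ynoic acid | CCCCCC(=O)CC(=O)C[C@H](O[Si](C)(C)C(C)(C)C)[C@@H](C=C)CC#CCCCC(=O)O
F8 | step 8 | 7-[(1R,2R,5S)-5-[tert-butyl(dimethyl)silyl]oxy-3-oxo-2-(3-oxooctyl)cyclopentyl]hept-5-ynoic acid | CCCCCC(=O)CC[C@H]1C(=O)C[C@H](O[Si](C)(C)C(C)(C)C)[C@@H]1CC#CCCCC(=O)O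
F9 | step 6 | methyl (8R,9S)-8-ethenyl-10-[2-(2-oxoheptyl)-1,3-dithian-2-yl]-9-(trimethylsilyloxy)dec-5-ynoate | CCCCCC(=O)CC1(C[C@H](O[Si](C)(C)C)[C@@H](C=C)CC#CCCCC(=O)OC)SCCCS1
F10 | step 2 | methyl nona-5,8-diynoate | COC(=O)CCCC#CCC#C
F11 | step 2 | methyl (E)-9-(4,4,5,5-tetramethyl-1,3,2-dioxaborolan-2-yl)non-8-en-5-ynoate | COC(=O)CCCC#CC/C=C/B1OC(C)(C)C(C)(C)O1
A1 | alternative 1 | (3aR,4R,5R,6aS)-4-formyl-2-oxohexahydro-2H-cyclopenta[b]furan-5-yl benzoate | O=C[C@H]1[C@H](OC(=O)c3ccccc3)C[C@@H]2OC(=O)C[C@H]12
A2 | alternative 2 | (R)-4-[tert-butyl(dimethyl)silyl]oxycyclopent-2-en-1-one | O=C1C[C@@H](O[Si](C)(C)C(C)(C)C)C=C1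
A3 | alternative 2 | oct-1-en-3-one | C=CC(=O)CCCCC
A4 | alternative 2 | methyl (Z)-7-[(1R,2R,5R)-5-[tert-butyl(dimethyl)silyl]oxy-3-oxo-2-(3-oxooctyl)cyclopentyl]hept-5-enoate | CCCCCC(=O)CC[C@H]1C(=O)C[C@@H](O[Si](C)(C)C(C)(C)C)[C@@H]1C/C=C\CCCC(=O)OC
A5 | alternative 3 | methyl (Z)-7-[(1R,2S,6aR)-2-[tert-butyl(dimethyl)silyl]oxy-5-oxo-4-pentyl-1,2,3,5,6,6a-hexahydropentalen-1-yl]hept-5-enoate | CCCCCC1=C2C[C@H](O[Si](C)(C)C(C)(C)C)[C@H](C/C=C\CCCC(=O)OC)[C@H]2CC1=O
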